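C1–C8a by opening a push–pull cyclopropane is the central disconnection; four lines set out the plan.

Cuts, in retrosynthetic order: the eight O-protecting groups (five benzyl ethers, three methyl esters); the Cα=Cβ alkene and then the O3'–Cα bond of the enol-ether side chain; the C4–O bond of a 4-oxo (enol) precursor; C1–C8a of ring B; last, C1–C3 and C2–C3 of a cyclopropane.
Enabling feature: C1 carries ring C, whose O4' lies para and can stabilise a cation at C1. C3 sits between a carboxyl carbon and C4, the carbon bonded to the electron-rich ring A. C1, C2 and C3 can therefore be stored as a push–pull cyclopropane whose C1–C3 bond is exchanged for C1–C8a.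
Forward order: rings A, C and D are bought as benzenes. The three-membered ring is made first, from an enal (ring C, C1, C2, C2-carboxyl carbon) and a bromo keto ester (ring A, C4, C3, C3-carboxyl carbon). It is then expanded to ring B, C4 is deoxygenated, and ring D is joined last through O3'.
Stereochemistry: C2 comes from an iminium–enamine cyclopropanation under (R)-diphenylprolinol trimethylsilyl ether. C1 is re-created trans to C2 in the ring expansion. The E enol ether comes from a kinetically controlled Still–Gennari olefination.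

Key step: step 9

Assumption: the bond symbols of the target string place O3' and ring D on opposite sides of the side-chain alkene, so the E isomer (ring D cis to CO2H) is the goal.
Remark: locants C1–C8a and ring letters A (fused benzene), B (dihydro ring), C (1-aryl group) and D (side-chain catechol) follow the target and are used for all intermediates.

Step 1
Reactants: 1 3',4'-dihydroxyacetophenone
Product: 2 3',4'-bis(benzyloxy)acetophenone
Conditions: BnBr (2.3 equiv), K2CO3, DMF, 60 °C
Reagents that add atoms: benzyl bromide, BrCc1ccccc1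
Why: Williamson ether synthesis on the two acidic phenols; benzyl ethers keep ring A electron-rich for the later arylation and can be removed at the end without reducing an alkene.

Step 2
Reactants: 2 3',4'-bis(benzyloxy)acetophenone; 3 dimethyl carbonate
Product: 4 methyl 3-[3,4-bis(benzyloxy)phenyl]-3-oxopropanoate
Conditions: NaH (2.5 equiv), toluene, reflux; then 1 M HCl
Reagents that add atoms: none
Why: Crossed Claisen condensation of the ketone enolate with a carbonate that cannot enolise, pulled to completion by deprotonation of the β-keto ester; the former methyl carbon becomes C3 and the new ester carbon its carboxyl group.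

Step 3
Reactants: 4 methyl 3-[3,4-bis(benzyloxy)phenyl]-3-oxopropanoate
Product: 5 methyl 2-bromo-3-[3,4-bis(benzyloxy)phenyl]-3-oxopropanoate (racemic)
Conditions: NBS (1.0 equiv), p-TsOH·H2O (10 mol %), CH2Cl2, 0 °C to rt
Reagents that add atoms: N-bromosuccinimide, O=C1CCC(=O)N1Br
Why: Electrophilic α-bromination of the highly enolised β-keto ester, which outruns attack on the acyl-deactivated ring A when one equivalent of NBS is used; the labile stereocentre is of no consequence.

Step 4
Reactants: 6 4-(benzyloxy)-3-hydroxybenzaldehyde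
Product: 7 3-acetoxy-4-(benzyloxy)benzaldehyde
Conditions: Ac2O, pyridine, CH2Cl2, rt
Reagents that add atoms: acetic anhydride, CC(=O)OC(C)=O
Why: Standard O-acetylation; the acetate masks O3' orthogonally to the benzyl ethers, should survive Lewis acid and triflation, and makes ring C a poorer competing nucleophile.

Step 5
Reactants: 7 3-acetoxy-4-(benzyloxy)benzaldehyde; 8 (triphenylphosphoranylidene)acetaldehyde
Product: 9 (E)-3-[3-acetoxy-4-(benzyloxy)phenyl]prop-2-enal
Conditions: 8 (1.1 equiv), toluene, 90 °C
Reagents that add atoms: none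
Why: Wittig reaction of a stabilised formyl ylide, which is E-selective and adds C2 and the future C2-carboxyl carbon under neutral conditions that leave the acetate alone.

Step 6
Reactants: 9 (E)-3-[3-acetoxy-4-(benzyloxy)phenyl]prop-2-enal; 5 methyl 2-bromo-3-[3,4-bis(benzyloxy)phenyl]-3-oxopropanoate
Product: 10 methyl (1S,2S,3R)-3-[3-acetoxy-4-(benzyloxy)phenyl]-1-[3,4-bis(benzyloxy)benzoyl]-2-formylcyclopropane-1-carboxylate
Conditions: (R)-2-[diphenyl(trimethylsilyloxy)methyl]pyrrolidine (20 mol %), 2,6-lutidine (1.1 equiv), CH2Cl2, 0 °C to rt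
Reagents that add atoms: none
Why: Organocatalytic Michael-initiated ring closure (iminium then enamine activation): the CPh2(OSiMe3) arm of the (R)-catalyst covers one face of the E iminium ion, so the enol of 5 adds to the open Re face of C1, and the enamine carbon C2 then displaces bromide from C3 in a 3-exo-tet SN2 step on the same face of the E alkene, which should give the trans C1/C2 cyclopropane with (S)-C2, while the epimer ratio at C3 is irrelevant because C3 becomes planar in step 9.

Step 7
Reactants: 10 formylcyclopropane (name as in step 6)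
Product: 11 (1S,2S,3R)-3-[3-acetoxy-4-(benzyloxy)phenyl]-2-[3,4-bis(benzyloxy)benzoyl]-2-(methoxycarbonyl)cyclopropane-1-carboxylic acid
Conditions: NaClO2, NaH2PO4, 2-methyl-2-butene, t-BuOH/THF/H2O, 0 °C to rt
Reagents that add atoms: sodium chlorite, [Na+].[O-]Cl=O
Why: Pinnick oxidation, buffered and mild enough to leave the push–pull cyclopropane, the acetate and the α-stereocentre C2 intact, with the alkene trapping HOCl before it can chlorinate the electron-rich rings.

Step 8
Reactants: 11 cyclopropanecarboxylic acid (name as in step 7)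
Product: 12 dimethyl (1S,2S,3R)-3-[3-acetoxy-4-(benzyloxy)phenyl]-1-[3,4-bis(benzyloxy)benzoyl]cyclopropane-1,2-dicarboxylate
Conditions: MeI, KHCO3, DMF, rt
Reagents that add atoms: iodomethane, CI
Why: SN2 O-alkylation of the carboxylate under weakly basic conditions that should neither cleave the aryl acetate nor epimerise C2.

Step 9
Reactants: 12 dimethyl (1S,2S,3R)-3-[3-acetoxy-4-(benzyloxy)phenyl]-1-[3,4-bis(benzyloxy)benzoyl]cyclopropane-1,2-dicarboxylate
Product: 13 dimethyl (1R,2S)-1-[3-acetoxy-4-(benzyloxy)phenyl]-6,7-bis(benzyloxy)-4-hydroxy-1,2-dihydronaphthalene-2,3-dicarboxylate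
Conditions: In(OTf)3 (30 mol %), 4 Å molecular sieves, CH2Cl2 (0.02 M), rt to 40 °C
Reagents that add atoms: none
Why: In(OTf)3 chelates the keto ester at C3 and so heterolyses C1–C3, the one cyclopropane bond with the donor (ring C, O4' para to C1) at one end and two acceptors at the other, to a C1 benzylic cation and an indium enolate spanning C3–C4. Rotation about C2–C3 and C3–C4 swings ring A over the cation, C8a (para to the 6-benzyloxy group) bonds to C1 in an intramolecular Friedel–Crafts alkylation, and rearomatisation with proton transfer to the enolate leaves the hydrogen-bonded enol. The closest known reaction type is the Lewis acid cyclisation of aryl 2-arylcyclopropyl ketones to 4-aryl-1-tetralones (aryl homo-Nazarov reaction), which also runs catalytically when an ester sits next to the ketone. Ring B closes in a six-membered mode, 6-exo-trig with respect to the quinone-methide-like C1=C1' bond of the cation, through a half-chair. The new stereocentre C1 is controlled by the untouched C2: ring A is tied to C3 and therefore reaches the face of C1 that C3 has just left, and the rotamer that turns C2–H rather than the C2 ester toward ring C (least allylic 1,3-strain, ester pseudoequatorial) puts ring C and the ester trans, that is (1R,2S). The step needs C1–C3 rather than C1–C2 cleavage (secured by chelation at the doubly activated C3), attack through C8a rather than the other ortho carbon C5, which is wedged between C4a and the 6-benzyloxy group, and C- rather than O-capture (a dihydrofuran from the enolate oxygen reopens under the same catalyst, whereas arylation is irreversible).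

Step 10
Reactants: 13 enol diester (name as in step 9)
Product: 14 dimethyl (1R,2S)-1-[3-acetoxy-4-(benzyloxy)phenyl]-6,7-bis(benzyloxy)-4-(trifluoromethylsulfonyloxy)-1,2-dihydronaphthalene-2,3-dicarboxylate
Conditions: Tf2O (1.2 equiv), i-Pr2NEt (1.5 equiv), CH2Cl2, −78 °C
Reagents that add atoms: triflic anhydride, O=S(=O)(OS(=O)(=O)C(F)(F)F)C(F)(F)F
Why: O-sulfonylation of the enol of a cyclic β-keto ester with a hindered amine at low temperature, the standard route to β-triflyloxy enoates; no other free OH is present.

Step 11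
Reactants: 14 enol triflate (name as in step 10)
Product: 15 dimethyl (1R,2S)-1-[3-acetoxy-4-(benzyloxy)phenyl]-6,7-bis(benzyloxy)-1,2-dihydronaphthalene-2,3-dicarboxylate
Conditions: Pd(OAc)2 (5 mol %), PPh3 (10 mol %), HCO2H (2 equiv), Et3N (3 equiv), DMF, 60 °C
Reagents that add atoms: none
Why: Palladium-catalysed formate reduction of an enol triflate: zerovalent palladium formed in situ inserts into C4–O, formate replaces triflate and loses CO2, and reductive elimination delivers C4–H with C3=C4 in place, while the homogeneous conditions spare benzyl ethers, acetate and both stereocentres.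

Step 12
Reactants: 15 acetate (name as in step 11)
Product: 16 dimethyl (1R,2S)-6,7-bis(benzyloxy)-1-[4-(benzyloxy)-3-hydroxyphenyl]-1,2-dihydronaphthalene-2,3-dicarboxylate
Conditions: K2CO3 (0.2 equiv), MeOH/CH2Cl2, 0 °C
Reagents that add atoms: none
Why: Base-catalysed transesterification that takes the activated aryl acetate quickly, is degenerate for the methyl esters, and can at worst return C2 to the favoured trans arrangement.

Step 13
Reactants: 17 methyl bis(2,2,2-trifluoroethyl)phosphonoacetate
Product: 18 methyl diazo[bis(2,2,2-trifluoroethoxy)phosphoryl]acetate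
Conditions: 4-acetamidobenzenesulfonyl azide, DBU, MeCN, 0 °C to rt
Reagents that add atoms: 4-acetamidobenzenesulfonyl azide, CC(=O)Nc1ccc(S(=O)(=O)N=[N+]=[N-])cc1
Why: Regitz diazo transfer to the acidic methylene group of the commercial Still–Gennari phosphonate.

Step 14
Reactants: 16 phenol (name as in step 12); 18 methyl diazo[bis(2,2,2-trifluoroethoxy)phosphoryl]acetate
Product: 19 dimethyl (1R,2S)-6,7-bis(benzyloxy)-1-[4-(benzyloxy)-3-{[bis(2,2,2-trifluoroethoxy)phosphoryl](methoxycarbonyl)methoxy}phenyl]-1,2-dihydronaphthalene-2,3-dicarboxylate (both epimers at the side-chain carbon)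
Conditions: Rh2(OAc)4 (2 mol %), toluene, 80 °C, slow addition of 18
Reagents that add atoms: none
Why: Rhodium carbenoid O–H insertion of a diazophosphonoacetate into a phenol, which is faster than attack on the electron-poor C3=C4 alkene or the benzyl ethers; the new side-chain stereocentre forms as a mixture and vanishes in the next step.

Step 15
Reactants: 19 aryloxyphosphonoacetate (name as in step 14); 20 3,4-bis(benzyloxy)benzaldehyde
Product: 21 dimethyl (1R,2S)-6,7-bis(benzyloxy)-1-[4-(benzyloxy)-3-{[(E)-2-[3,4-bis(benzyloxy)phenyl]-1-(methoxycarbonyl)ethenyl]oxy}phenyl]-1,2-dihydronaphthalene-2,3-dicarboxylate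
Conditions: KN(SiMe3)2 (1.0 equiv), 18-crown-6 (4 equiv), THF, −78 °C; then 20, −78 to −40 °C
Reagents that add atoms: none
Why: Still–Gennari variant of the Horner–Wadsworth–Emmons reaction: with the trifluoroethyl phosphonate and a dissociated potassium ion the first-formed adduct collapses faster than it reverts, so ring D should end up cis to the ester, which is the E isomer here because O3' outranks the ester carbon, and the phosphonate C–H is by far the most acidic site, so one equivalent of base leaves C2 alone.

Step 16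
Reactants: 21 trimethyl ester (name as in step 15)
Product: 22 (1R,2S)-6,7-bis(benzyloxy)-1-[4-(benzyloxy)-3-{[(E)-2-[3,4-bis(benzyloxy)phenyl]-1-carboxyethenyl]oxy}phenyl]-1,2-dihydronaphthalene-2,3-dicarboxylic acid
Conditions: LiOH (12 equiv), THF/MeOH/H2O, argon, 40 °C; then 1 M HCl, 0 °C
Reagents that add atoms: lithium hydroxide, [Li+].[OH-]
Why: Saponification (BAc2) of all three methyl esters while the phenols are still benzylated, which keeps free catechols away from base and air; the trans C1/C2 arrangement is the thermodynamic one, so reversible deprotonation at C2 should do no harm.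

Step 17
Reactants: 22 penta-O-benzyl triacid (name as in step 16)
Product: 23 (1R,2S)-1-[3-{[(E)-1-carboxy-2-(3,4-dihydroxyphenyl)ethenyl]oxy}-4-hydroxyphenyl]-6,7-dihydroxy-1,2-dihydronaphthalene-2,3-dicarboxylic acid (CNP0241205.1)
Conditions: BCl3 (15 equiv), C6HMe5 (20 equiv), CH2Cl2, −78 °C; aqueous THF quench
Reagents that add atoms: none
Why: Lewis acid debenzylation with a non-basic cation scavenger: BCl3 activates each aryl benzyl ether, pentamethylbenzene takes up the benzyl cation by Friedel–Crafts alkylation before it can attack the catechol rings, and at −78 °C neither alkene nor the aryl vinyl ether bond should be touched, which hydrogenolysis could not guarantee.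

Compound list
1 | 3',4'-dihydroxyacetophenone | CC(=O)c1ccc(O)c(O)c1 | starting material
2 | 3',4'-bis(benzyloxy)acetophenone | CC(=O)c1ccc(OCc2ccccc2)c(OCc2ccccc2)c1 | intermediate
3 | dimethyl carbonate | COC(=O)OC | starting material
4 | methyl 3-[3,4-bis(benzyloxy)phenyl]-3-oxopropanoate | COC(=O)CC(=O)c1ccc(OCc2ccccc2)c(OCc2ccccc2)c1 | intermediate
5 | methyl 2-bromo-3-[3,4-bis(benzyloxy)phenyl]-3-oxopropanoate (racemic) | COC(=O)C(Br)C(=O)c1ccc(OCc2ccccc2)c(OCc2ccccc2)c1 | intermediate
6 | 4-(benzyloxy)-3-hydroxybenzaldehyde | O=Cc1ccc(OCc2ccccc2)c(O)c1 | starting material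
7 | 3-acetoxy-4-(benzyloxy)benzaldehyde | CC(=O)Oc1cc(C=O)ccc1OCc1ccccc1 | intermediate
8 | (triphenylphosphoranylidene)acetaldehyde | O=CC=P(c1ccccc1)(c1ccccc1)c1ccccc1 | starting material
9 | (E)-3-[3-acetoxy-4-(benzyloxy)phenyl]prop-2-enal | CC(=O)Oc1cc(/C=C/C=O)ccc1OCc1ccccc1 | intermediate
10 | methyl (1S,2S,3R)-3-[3-acetoxy-4-(benzyloxy)phenyl]-1-[3,4-bis(benzyloxy)benzoyl]-2-formylcyclopropane-1-carboxylate (drawn as the C3 epimer with the aroyl group trans to ring C; the other C3 epimer serves equally) | O=C[C@H]1[C@H](c2ccc(OCc3ccccc3)c(OC(C)=O)c2)[C@@]1(C(=O)OC)C(=O)c1ccc(OCc2ccccc2)c(OCc2ccccc2)c1 | intermediate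
11 | (1S,2S,3R)-3-[3-acetoxy-4-(benzyloxy)phenyl]-2-[3,4-bis(benzyloxy)benzoyl]-2-(methoxycarbonyl)cyclopropane-1-carboxylic acid | OC(=O)[C@H]1[C@H](c2ccc(OCc3ccccc3)c(OC(C)=O)c2)[C@@]1(C(=O)OC)C(=O)c1ccc(OCc2ccccc2)c(OCc2ccccc2)c1 | intermediate
12 | dimethyl (1S,2S,3R)-3-[3-acetoxy-4-(benzyloxy)phenyl]-1-[3,4-bis(benzyloxy)benzoyl]cyclopropane-1,2-dicarboxylate | COC(=O)[C@H]1[C@H](c2ccc(OCc3ccccc3)c(OC(C)=O)c2)[C@@]1(C(=O)OC)C(=O)c1ccc(OCc2ccccc2)c(OCc2ccccc2)c1 | intermediate
13 | dimethyl (1R,2S)-1-[3-acetoxy-4-(benzyloxy)phenyl]-6,7-bis(benzyloxy)-4-hydroxy-1,2-dihydronaphthalene-2,3-dicarboxylate | COC(=O)C1=C(O)c2cc(OCc3ccccc3)c(OCc3ccccc3)cc2[C@@H](c2ccc(OCc3ccccc3)c(OC(C)=O)c2)[C@@H]1C(=O)OC | intermediate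
14 | dimethyl (1R,2S)-1-[3-acetoxy-4-(benzyloxy)phenyl]-6,7-bis(benzyloxy)-4-(trifluoromethylsulfonyloxy)-1,2-dihydronaphthalene-2,3-dicarboxylate | COC(=O)C1=C(OS(=O)(=O)C(F)(F)F)c2cc(OCc3ccccc3)c(OCc3ccccc3)cc2[C@@H](c2ccc(OCc3ccccc3)c(OC(C)=O)c2)[C@@H]1C(=O)OC | intermediate
15 | dimethyl (1R,2S)-1-[3-acetoxy-4-(benzyloxy)phenyl]-6,7-bis(benzyloxy)-1,2-dihydronaphthalene-2,3-dicarboxylate | COC(=O)C1=Cc2cc(OCc3ccccc3)c(OCc3ccccc3)cc2[C@@H](c2ccc(OCc3ccccc3)c(OC(C)=O)c2)[C@@H]1C(=O)OC | intermediate
16 | dimethyl (1R,2S)-6,7-bis(benzyloxy)-1-[4-(benzyloxy)-3-hydroxyphenyl]-1,2-dihydronaphthalene-2,3-dicarboxylate | COC(=O)C1=Cc2cc(OCc3ccccc3)c(OCc3ccccc3)cc2[C@@H](c2ccc(OCc3ccccc3)c(O)c2)[C@@H]1C(=O)OC | intermediate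
17 | methyl bis(2,2,2-trifluoroethyl)phosphonoacetate | COC(=O)CP(=O)(OCC(F)(F)F)OCC(F)(F)F | starting material
18 | methyl diazo[bis(2,2,2-trifluoroethoxy)phosphoryl]acetate | COC(=O)C(=[N+]=[N-])P(=O)(OCC(F)(F)F)OCC(F)(F)F | intermediate
19 | dimethyl (1R,2S)-6,7-bis(benzyloxy)-1-[4-(benzyloxy)-3-{[bis(2,2,2-trifluoroethoxy)phosphoryl](methoxycarbonyl)methoxy}phenyl]-1,2-dihydronaphthalene-2,3-dicarboxylate (both epimers at the side-chain carbon) | COC(=O)C1=Cc2cc(OCc3ccccc3)c(OCc3ccccc3)cc2[C@@H](c2ccc(OCc3ccccc3)c(OC(C(=O)OC)P(=O)(OCC(F)(F)F)OCC(F)(F)F)c2)[C@@H]1C(=O)OC | intermediate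
20 | 3,4-bis(benzyloxy)benzaldehyde | O=Cc1ccc(OCc2ccccc2)c(OCc2ccccc2)c1 | starting material
21 | dimethyl (1R,2S)-6,7-bis(benzyloxy)-1-[4-(benzyloxy)-3-{[(E)-2-[3,4-bis(benzyloxy)phenyl]-1-(methoxycarbonyl)ethenyl]oxy}phenyl]-1,2-dihydronaphthalene-2,3-dicarboxylate | COC(=O)C1=Cc2cc(OCc3ccccc3)c(OCc3ccccc3)cc2[C@@H](c2ccc(OCc3ccccc3)c(O/C(=C/c3ccc(OCc4ccccc4)c(OCc4ccccc4)c3)C(=O)OC)c2)[C@@H]1C(=O)OC | intermediate
22 | (1R,2S)-6,7-bis(benzyloxy)-1-[4-(benzyloxy)-3-{[(E)-2-[3,4-bis(benzyloxy)phenyl]-1-carboxyethenyl]oxy}phenyl]-1,2-dihydronaphthalene-2,3-dicarboxylic acid | O=C(O)C1=Cc2cc(OCc3ccccc3)c(OCc3ccccc3)cc2[C@@H](c2ccc(OCc3ccccc3)c(O/C(=C/c3ccc(OCc4ccccc4)c(OCc4ccccc4)c3)C(=O)O)c2)[C@@H]1C(=O)O | intermediate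
23 | (1R,2S)-1-[3-{[(E)-1-carboxy-2-(3,4-dihydroxyphenyl)ethenyl]oxy}-4-hydroxyphenyl]-6,7-dihydroxy-1,2-dihydronaphthalene-2,3-dicarboxylic acid | O=C(O)C1=Cc2cc(O)c(O)cc2[C@@H](c2ccc(O)c(O/C(=C/c3ccc(O)c(O)c3)C(=O)O)c2)[C@@H]1C(=O)O | target

Total step count: 17. Longest linear sequence: 14 steps (steps 1–3, 6–12 and 14–17).

Steps most likely to fail

Step 9. The metal-bound C4 carbonyl makes ring A a weak nucleophile. The opened dipole may therefore be drained by capture at the enolate oxygen, by proton loss from C2 (which would also erase the only stereocentre), or by loss of benzyl from O4'.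
The fallback sets out from 12 and comes back at 13, and it splits the rearrangement into two separate events.
- 12 is first opened at C1 with methanol (MeOH, Sc(OTf)3 10 mol %, CH2Cl2, 0 °C) to the acyclic benzylic methyl ether F1, in which C2 is unchanged.
- F1 is then ionised with catalytic TfOH in hexafluoroisopropanol. No metal sits on the β-keto ester, which is present as its enol, so ring A is attached to a donor carbon rather than to a complexed carbonyl.
- The same C1–C8a bond closes under the same control by C2.

Step 15. With a slow, electron-rich aldehyde the adducts may equilibrate and erode the kinetic E selectivity, and the hindered carbanion may add sluggishly, so that deprotonation at C2 starts to compete.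
The fallback sets out from 16, 17 and 20 and comes back at 21, bypassing 19. It fixes the alkene geometry on a small fragment before it is attached.
- 17 is brominated twice (Br2, aqueous NaOH, 0 °C) to the dibromophosphonoacetate F2.
- F2 is reduced with SnCl2 (EtOH/H2O) to the monobromophosphonoacetate F3.
- Olefination of 20 with F3 (t-BuOK, 18-crown-6, THF, −78 °C) should give methyl (E)-2-bromo-3-[3,4-bis(benzyloxy)phenyl]acrylate F4, which can be purified to one isomer.
- Ullmann-type vinylation of phenol 16 with F4 (CuI, N,N-dimethylglycine hydrochloride, Cs2CO3, dioxane, 60–80 °C) is expected to keep the alkene geometry. The β-hydrogen of this isomer is syn to bromine, so base-induced anti elimination to the alkyne should be slow.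

Step 6. Three processes may lower conversion and enantiopurity, and this step is the sole source of chirality: bromine transfer from the bromo keto ester to the amine catalyst, slow addition to an electron-rich iminium ion, and amine-induced reopening of the strained product.
The fallback sets out from 4 and 9 and comes back at 10. It brings in the halogen only after C1–C3 has been made.
- Keto ester 4 is added to 9 under the same (R)-catalyst with benzoic acid as co-catalyst (toluene, rt) to give the Michael adduct F5, with C1 set by the catalyst.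
- I2 and Et3N are then added to the same flask, and the 1,3-dicarbonyl carbon C3 is iodinated to the tertiary iodide F6.
- The enamine carbon C2 displaces iodide from F6 in a 3-exo-tet closure, trans to ring C.

Further compounds
F1 | step 9 | dimethyl 2-{[3-acetoxy-4-(benzyloxy)phenyl](methoxy)methyl}-3-[3,4-bis(benzyloxy)benzoyl]butanedioate, C2 of the target numbering unchanged, mixture at C1 and C3 | COC(=O)[C@H](C(C(=O)OC)C(=O)c1ccc(OCc2ccccc2)c(OCc2ccccc2)c1)C(OC)c1ccc(OCc2ccccc2)c(OC(C)=O)c1
F2 | step 15 | methyl dibromo[bis(2,2,2-trifluoroethoxy)phosphoryl]acetate | COC(=O)C(Br)(Br)P(=O)(OCC(F)(F)F)OCC(F)(F)F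
F3 | step 15 | methyl bromo[bis(2,2,2-trifluoroethoxy)phosphoryl]acetate | COC(=O)C(Br)P(=O)(OCC(F)(F)F)OCC(F)(F)F
F4 | step 15 | methyl (E)-2-bromo-3-[3,4-bis(benzyloxy)phenyl]acrylate | Br/C(=C/c1ccc(OCc2ccccc2)c(OCc2ccccc2)c1)C(=O)OC
F5 | step 6 | methyl (3S)-3-[3-acetoxy-4-(benzyloxy)phenyl]-2-[3,4-bis(benzyloxy)benzoyl]-5-oxopentanoate, mixture at the dicarbonyl carbon | O=CC[C@H](c1ccc(OCc2ccccc2)c(OC(C)=O)c1)C(C(=O)OC)C(=O)c1ccc(OCc2ccccc2)c(OCc2ccccc2)c1
F6 | step 6 | methyl 3-[3-acetoxy-4-(benzyloxy)phenyl]-2-[3,4-bis(benzyloxy)benzoyl]-2-iodo-5-oxopentanoate, aryl-bearing carbon as in F5, mixture at the iodinated carbon | O=CC[C@H](c1ccc(OCc2ccccc2)c(OC(C)=O)c1)C(I)(C(=O)OC)C(=O)c1ccc(OCc2ccccc2)c(OCc2ccccc2)c1
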